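**Plan**

- Retrosynthetic cuts, in order: the O–Si bonds and the isopropylidene acetal (last two steps); C1′–C2′ together with C3′–CH3 (key step, from a C2′≡C3′ alkyne, Me3Al and an aryloxymethyl chloride); C5′–C6′ (alkylzinc/alkenyl iodide coupling); C7′–CH3 (first methylalumination, giving C6′–I); C7′–C8′ (acetylide on a triflate); the two C11′–CH3 bonds (Grignard).
- Enabling feature: C3′ carries a methyl group cis to the oxygen-bound C1′ methylene across C2′=C3′. That is the imprint of syn CH3–Al addition to a terminal C2′≡C3′ alkyne followed by capture of C2′ by an ArO–CH2 cation, so the O7–C1′ bond comes in with the coumarin bicycle (benzene ring fused to the pyranone) and is never made by allylation.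
- Forward, the chain grows from C11′ towards C1′: L-tartrate acetonide (C8′–C11′), propargyl dioxolane (C6′, C7′ added), E-iodoalkene, enyne (C2′–C5′ added), then the key step joins C1′ and the coumarin. No ring is formed; the dioxolane and the coumarin are bought in.
- Stereochemistry: C9′ (S) and C10′ (R) are C2 and C3 of L-tartaric acid, held as the trans-dioxolane and never touched. Both E alkenes come from syn methylalumination with retentive replacement of aluminium.

Key step: step 11

Remark: the side chain is numbered C1′ (OCH2) to C11′ (tertiary carbinol carbon), and the C11′ hydroxyl is carried as a triethylsilyl ether through both organoaluminium steps.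

**Route**

Step 1
Reactants: 1 dimethyl 2,3-O-isopropylidene-L-tartrate
Product: 2 methyl (4R,5S)-5-(hydroxymethyl)-2,2-dimethyl-1,3-dioxolane-4-carboxylate
Conditions: NaBH4 (0.6 equiv), MeOH, −10 °C to 0 °C; unreacted 1 recovered
Reagents that add atoms: none
Why: Borohydride reduction of an α-alkoxy-activated ester with a deficit of hydride should stop largely at the mono-alcohol, and since the two esters of the C2-symmetric diester are equivalent no regio- or stereochemical question arises.

Step 2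
Reactants: 2 methyl (4R,5S)-5-(hydroxymethyl)-2,2-dimethyl-1,3-dioxolane-4-carboxylate
Product: 3 2-[(4R,5S)-5-(hydroxymethyl)-2,2-dimethyl-1,3-dioxolan-4-yl]propan-2-ol
Conditions: MeMgBr (4 equiv), THF, 0 °C to rt; aqueous work-up
Reagents that add atoms: methylmagnesium bromide, C[Mg]Br
Why: Double Grignard addition to the ester, after the first equivalent has deprotonated the hydroxyl, should give the tertiary carbinol that becomes C11′ without touching the dioxolane stereocentres.

Step 3
Reactants: 3 2-[(4R,5S)-5-(hydroxymethyl)-2,2-dimethyl-1,3-dioxolan-4-yl]propan-2-ol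
Product: 5 {(4S,5R)-2,2-dimethyl-5-[2-(triethylsilyloxy)propan-2-yl]-1,3-dioxolan-4-yl}methyl trifluoromethanesulfonate, via hydroxy triflate 4 (not isolated)
Conditions: Tf2O (1.05 equiv), 2,6-lutidine (3 equiv), CH2Cl2, −78 °C; then TESOTf (1.3 equiv), −78 °C to 0 °C; cold work-up, used at once
Reagents that add atoms: trifluoromethanesulfonic anhydride, O=S(=O)(OS(=O)(=O)C(F)(F)F)C(F)(F)F; triethylsilyl trifluoromethanesulfonate, CC[Si](CC)(CC)OS(=O)(=O)C(F)(F)F
Why: One-pot triflation–silylation of a diol: Tf2O at −78 °C should select the primary over the hindered tertiary hydroxyl, which the silyl triflate then caps, so that no alkoxide is later available to assist acetonide opening by aluminium Lewis acids or to intercept the oxocarbenium ion.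

Step 4
Reactants: 5 {(4S,5R)-2,2-dimethyl-5-[2-(triethylsilyloxy)propan-2-yl]-1,3-dioxolan-4-yl}methyl trifluoromethanesulfonate
Product: 7 triethyl({2-[(4R,5S)-2,2-dimethyl-5-(prop-2-yn-1-yl)-1,3-dioxolan-4-yl]propan-2-yl}oxy)silane, via silylalkyne 6 (not isolated)
Conditions: ethynyltrimethylsilane, n-BuLi, THF, −78 °C; 5, DMPU, −78 °C to −20 °C; then MeOH, K2CO3, rt
Reagents that add atoms: ethynyltrimethylsilane, C#C[Si](C)(C)C
Why: SN2 alkylation of lithium (trimethylsilyl)acetylide by the primary triflate should form C7′–C8′, and methanolysis of the alkynyl C–Si bond in the same flask should release the terminal alkyne while the tertiary triethylsilyl ether persists.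

Step 5
Reactants: 7 triethyl({2-[(4R,5S)-2,2-dimethyl-5-(prop-2-yn-1-yl)-1,3-dioxolan-4-yl]propan-2-yl}oxy)silane; 8 trimethylaluminium
Product: 10 triethyl({2-[(4R,5S)-5-[(2E)-3-iodo-2-methylprop-2-en-1-yl]-2,2-dimethyl-1,3-dioxolan-4-yl]propan-2-yl}oxy)silane, via alkenylalane 9 (not isolated)
Conditions: Me3Al (3 equiv), Cp2ZrCl2 (0.25 equiv), H2O (1.5 equiv), CH2Cl2, −25 °C; then I2, THF, −25 °C to 0 °C
Reagents that add atoms: trimethylaluminium (compound 8), C[Al](C)C; iodine, II
Why: Zirconium-catalysed syn methylalumination (Negishi carboalumination) should place CH3 on internal C7′ and aluminium on terminal C6′, and iodinolysis of the C–Al bond with retention should give the E-iodoalkene, the water-accelerated variant being chosen so that the acetonide meets Me3Al only below −20 °C.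

Step 6
Reactants: 10 triethyl({2-[(4R,5S)-5-[(2E)-3-iodo-2-methylprop-2-en-1-yl]-2,2-dimethyl-1,3-dioxolan-4-yl]propan-2-yl}oxy)silane; 11 4-bromo-1-(trimethylsilyl)but-1-yne
Product: 13 trimethyl[(5E)-7-{(4S,5R)-2,2-dimethyl-5-[2-(triethylsilyloxy)propan-2-yl]-1,3-dioxolan-4-yl}-6-methylhept-5-en-1-yn-1-yl]silane, via alkylzinc bromide 12 (not isolated)
Conditions: 11 (1.5 equiv), Zn dust, I2 (5 mol %), DMA, 70 °C; then 10, Pd(PPh3)4 (5 mol %), THF, rt to 45 °C
Reagents that add atoms: none
Why: Zinc insertion into the primary bromide and Negishi alkyl–alkenyl coupling under zerovalent palladium should forge C5′–C6′ with retention of the alkene geometry, the silyl cap keeping the alkyne out of the organometallic chemistry.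

Step 7
Reactants: 13 trimethyl[(5E)-7-{(4S,5R)-2,2-dimethyl-5-[2-(triethylsilyloxy)propan-2-yl]-1,3-dioxolan-4-yl}-6-methylhept-5-en-1-yn-1-yl]silane
Product: 14 triethyl({2-[(4R,5S)-2,2-dimethyl-5-[(2E)-2-methylhept-2-en-6-yn-1-yl]-1,3-dioxolan-4-yl]propan-2-yl}oxy)silane
Conditions: K2CO3, MeOH, rt
Reagents that add atoms: none
Why: Base-mediated protodesilylation of the alkynylsilane should leave the tertiary silyl ether, the acetonide and the trisubstituted alkene untouched.

Step 8
Reactants: 15 5,7-dihydroxycoumarin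
Product: 16 5-hydroxy-7-[(methylsulfanyl)methoxy]-2H-chromen-2-one
Conditions: ClCH2SMe (1.05 equiv), K2CO3 (1.1 equiv), NaI (0.1 equiv), DMF, 0 °C to rt
Reagents that add atoms: chloromethyl methyl sulfide, CSCCl
Why: Williamson O-alkylation in which the 7-OH, para to C4a and unhindered, is the more acidic and more accessible phenol (the 5-OH sits peri to C4–H), so one equivalent of base should give chiefly the 7-O-methylthiomethyl ether.

Step 9
Reactants: 16 5-hydroxy-7-[(methylsulfanyl)methoxy]-2H-chromen-2-one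
Product: 17 7-[(methylsulfanyl)methoxy]-5-(triisopropylsilyloxy)-2H-chromen-2-one
Conditions: TIPSCl (1.3 equiv), imidazole (2.5 equiv), DMF, rt to 40 °C
Reagents that add atoms: triisopropylsilyl chloride, CC(C)[Si](Cl)(C(C)C)C(C)C
Why: Standard silylation of the remaining phenol should give an aryl silyl ether that withstands sulfuryl chloride and the organoaluminium step and is removed by fluoride at the end.

Step 10
Reactants: 17 7-[(methylsulfanyl)methoxy]-5-(triisopropylsilyloxy)-2H-chromen-2-one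
Product: 18 7-(chloromethoxy)-5-(triisopropylsilyloxy)-2H-chromen-2-one
Conditions: SO2Cl2 (1.0 equiv), cyclohexene (2 equiv), CH2Cl2, −78 °C to 0 °C; concentrated, crude 18 used at once
Reagents that add atoms: sulfuryl chloride, O=S(=O)(Cl)Cl
Why: Chlorinolysis of the O,S-acetal (sulfide to chlorosulfonium ion, then fragmentation to the chloromethyl ether and methanesulfenyl chloride) is the usual conversion of methylthiomethyl ethers and should outrun chlorination of the arene at −78 °C, with cyclohexene scavenging the sulfenyl chloride.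

Step 11
Reactants: 14 triethyl({2-[(4R,5S)-2,2-dimethyl-5-[(2E)-2-methylhept-2-en-6-yn-1-yl]-1,3-dioxolan-4-yl]propan-2-yl}oxy)silane; 8 trimethylaluminium; 18 7-(chloromethoxy)-5-(triisopropylsilyloxy)-2H-chromen-2-one
Product: 20 7-{[(2E,6E)-8-{(4S,5R)-2,2-dimethyl-5-[2-(triethylsilyloxy)propan-2-yl]-1,3-dioxolan-4-yl}-3,7-dimethylocta-2,6-dien-1-yl]oxy}-5-(triisopropylsilyloxy)-2H-chromen-2-one, via alkenylalane 19 (not isolated)
Conditions: Me3Al (2.5 equiv), Cp2ZrCl2 (0.25 equiv), H2O (1 equiv), CH2Cl2, −25 °C; volatiles stripped in vacuo at 0 °C; then 18 (1.3 equiv), CH2Cl2, −25 °C to 0 °C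
Reagents that add atoms: trimethylaluminium (compound 8), C[Al](C)C
Why: Proposed new method: the methylzirconium–aluminium species formed from Me3Al and Cp2ZrCl2 adds CH3 and the metal syn across C2′≡C3′ of 14, methyl to the substituted C3′ and aluminium to the terminal C2′, to give alkenylalane 19; chloroaluminium species then ionise 18 to an aryloxy-stabilised oxocarbenium ion that attacks C2′ ipso to aluminium, the charge developing at tertiary C3′ being stabilised by the β C–Al bond, and loss of the dimethylaluminium group forms C1′–C2′ with retention. The closest known reaction type is the zirconium-catalysed methylalumination of terminal alkynes with capture of the alkenylalane by chloromethyl alkyl ethers; an aryloxymethyl chloride has not been used as the trap and its oxocarbenium ion is less stabilised, which is the unproven element. No ring is closed and no stereocentre is formed; the only stereochemical element created is the C2′=C3′ geometry, fixed as E (CH3 cis to C1′) by syn addition and retentive substitution. The step needs aluminium at the terminal carbon, which the terminal alkyne ensures, and transfer of the alkenyl rather than a methyl group to the cation, which the higher π-nucleophilicity of the alkenyl–aluminium bond and the stripping of excess Me3Al before 18 is added should favour. It also needs the acetonide, both silyl ethers and the lactone to survive, for which the tertiary hydroxyl is capped (no aluminium alkoxide next to the dioxolane) and the temperature is kept at or below 0 °C.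

Step 12
Reactants: 20 7-{[(2E,6E)-8-{(4S,5R)-2,2-dimethyl-5-[2-(triethylsilyloxy)propan-2-yl]-1,3-dioxolan-4-yl}-3,7-dimethylocta-2,6-dien-1-yl]oxy}-5-(triisopropylsilyloxy)-2H-chromen-2-one
Product: 21 5-hydroxy-7-{[(2E,6E)-8-[(4S,5R)-5-(2-hydroxypropan-2-yl)-2,2-dimethyl-1,3-dioxolan-4-yl]-3,7-dimethylocta-2,6-dien-1-yl]oxy}-2H-chromen-2-one
Conditions: Bu4NF (3 equiv), THF, 0 °C to rt; aqueous work-up
Reagents that add atoms: none
Why: Fluoride-mediated desilylation should cleave the aryl triisopropylsilyl ether quickly and the tertiary triethylsilyl ether more slowly, while the acetonide, the allylic aryl ether and the lactone are inert to Bu4NF.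

Step 13
Reactants: 21 5-hydroxy-7-{[(2E,6E)-8-[(4S,5R)-5-(2-hydroxypropan-2-yl)-2,2-dimethyl-1,3-dioxolan-4-yl]-3,7-dimethylocta-2,6-dien-1-yl]oxy}-2H-chromen-2-one
Product: 22 5-hydroxy-7-{[(2E,6E,9S,10R)-9,10,11-trihydroxy-3,7,11-trimethyldodeca-2,6-dien-1-yl]oxy}-2H-chromen-2-one
Conditions: AcOH/H2O (4:1), 45 °C
Reagents that add atoms: none
Why: Acid-catalysed hydrolysis of the isopropylidene acetal should free the 9′,10′-diol without epimerisation, since no C–O bond at C9′ or C10′ is broken, and acetic acid is expected to be too weak to ionise the allylic aryl ether or protonate the trisubstituted alkenes.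

**Compound list**

1 | dimethyl (4R,5R)-2,2-dimethyl-1,3-dioxolane-4,5-dicarboxylate (dimethyl 2,3-O-isopropylidene-L-tartrate) | COC(=O)[C@@H]1OC(C)(C)O[C@H]1C(=O)OC | starting material
2 | methyl (4R,5S)-5-(hydroxymethyl)-2,2-dimethyl-1,3-dioxolane-4-carboxylate | COC(=O)[C@@H]1OC(C)(C)O[C@H]1CO | intermediate
3 | 2-[(4R,5S)-5-(hydroxymethyl)-2,2-dimethyl-1,3-dioxolan-4-yl]propan-2-ol | CC(C)(O)[C@@H]1OC(C)(C)O[C@H]1CO | intermediate
4 | [(4S,5R)-5-(2-hydroxypropan-2-yl)-2,2-dimethyl-1,3-dioxolan-4-yl]methyl trifluoromethanesulfonate (not isolated) | CC(C)(O)[C@@H]1OC(C)(C)O[C@H]1COS(=O)(=O)C(F)(F)F | intermediate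
5 | {(4S,5R)-2,2-dimethyl-5-[2-(triethylsilyloxy)propan-2-yl]-1,3-dioxolan-4-yl}methyl trifluoromethanesulfonate | CC[Si](CC)(CC)OC(C)(C)[C@@H]1OC(C)(C)O[C@H]1COS(=O)(=O)C(F)(F)F | intermediate
6 | trimethyl(3-{(4S,5R)-2,2-dimethyl-5-[2-(triethylsilyloxy)propan-2-yl]-1,3-dioxolan-4-yl}prop-1-yn-1-yl)silane (not isolated) | CC[Si](CC)(CC)OC(C)(C)[C@@H]1OC(C)(C)O[C@H]1CC#C[Si](C)(C)C | intermediate
7 | triethyl({2-[(4R,5S)-2,2-dimethyl-5-(prop-2-yn-1-yl)-1,3-dioxolan-4-yl]propan-2-yl}oxy)silane | CC[Si](CC)(CC)OC(C)(C)[C@@H]1OC(C)(C)O[C@H]1CC#C | intermediate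
8 | trimethylaluminium | C[Al](C)C | starting material
9 | dimethyl[(1E)-3-{(4S,5R)-2,2-dimethyl-5-[2-(triethylsilyloxy)propan-2-yl]-1,3-dioxolan-4-yl}-2-methylprop-1-en-1-yl]aluminium (not isolated) | C[Al](C)/C=C(\C)C[C@@H]1OC(C)(C)O[C@H]1C(C)(C)O[Si](CC)(CC)CC | intermediate
10 | triethyl({2-[(4R,5S)-5-[(2E)-3-iodo-2-methylprop-2-en-1-yl]-2,2-dimethyl-1,3-dioxolan-4-yl]propan-2-yl}oxy)silane | I/C=C(\C)C[C@@H]1OC(C)(C)O[C@H]1C(C)(C)O[Si](CC)(CC)CC | intermediate
11 | 4-bromo-1-(trimethylsilyl)but-1-yne | C[Si](C)(C)C#CCCBr | starting material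
12 | bromo[4-(trimethylsilyl)but-3-yn-1-yl]zinc (not isolated) | C[Si](C)(C)C#CCC[Zn]Br | intermediate
13 | trimethyl[(5E)-7-{(4S,5R)-2,2-dimethyl-5-[2-(triethylsilyloxy)propan-2-yl]-1,3-dioxolan-4-yl}-6-methylhept-5-en-1-yn-1-yl]silane | C[Si](C)(C)C#CCC/C=C(\C)C[C@@H]1OC(C)(C)O[C@H]1C(C)(C)O[Si](CC)(CC)CC | intermediate
14 | triethyl({2-[(4R,5S)-2,2-dimethyl-5-[(2E)-2-methylhept-2-en-6-yn-1-yl]-1,3-dioxolan-4-yl]propan-2-yl}oxy)silane | C#CCC/C=C(\C)C[C@@H]1OC(C)(C)O[C@H]1C(C)(C)O[Si](CC)(CC)CC | intermediate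
15 | 5,7-dihydroxy-2H-chromen-2-one (5,7-dihydroxycoumarin) | O=c1ccc2c(O)cc(O)cc2o1 | starting material
16 | 5-hydroxy-7-[(methylsulfanyl)methoxy]-2H-chromen-2-one | CSCOc1cc(O)c2ccc(=O)oc2c1 | intermediate
17 | 7-[(methylsulfanyl)methoxy]-5-(triisopropylsilyloxy)-2H-chromen-2-one | CSCOc1cc(O[Si](C(C)C)(C(C)C)C(C)C)c2ccc(=O)oc2c1 | intermediate
18 | 7-(chloromethoxy)-5-(triisopropylsilyloxy)-2H-chromen-2-one | ClCOc1cc(O[Si](C(C)C)(C(C)C)C(C)C)c2ccc(=O)oc2c1 | intermediate
19 | dimethyl[(1E,5E)-7-{(4S,5R)-2,2-dimethyl-5-[2-(triethylsilyloxy)propan-2-yl]-1,3-dioxolan-4-yl}-2,6-dimethylhepta-1,5-dien-1-yl]aluminium (not isolated) | C[Al](C)/C=C(\C)CC/C=C(\C)C[C@@H]1OC(C)(C)O[C@H]1C(C)(C)O[Si](CC)(CC)CC | intermediate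
20 | 7-{[(2E,6E)-8-{(4S,5R)-2,2-dimethyl-5-[2-(triethylsilyloxy)propan-2-yl]-1,3-dioxolan-4-yl}-3,7-dimethylocta-2,6-dien-1-yl]oxy}-5-(triisopropylsilyloxy)-2H-chromen-2-one | C/C(=C\COc1cc(O[Si](C(C)C)(C(C)C)C(C)C)c2ccc(=O)oc2c1)CC/C=C(\C)C[C@@H]1OC(C)(C)O[C@H]1C(C)(C)O[Si](CC)(CC)CC | intermediate
21 | 5-hydroxy-7-{[(2E,6E)-8-[(4S,5R)-5-(2-hydroxypropan-2-yl)-2,2-dimethyl-1,3-dioxolan-4-yl]-3,7-dimethylocta-2,6-dien-1-yl]oxy}-2H-chromen-2-one | C/C(=C\COc1cc(O)c2ccc(=O)oc2c1)CC/C=C(\C)C[C@@H]1OC(C)(C)O[C@H]1C(C)(C)O | intermediate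
22 | 5-hydroxy-7-{[(2E,6E,9S,10R)-9,10,11-trihydroxy-3,7,11-trimethyldodeca-2,6-dien-1-yl]oxy}-2H-chromen-2-one | C/C(=C\COc1cc(O)c2ccc(=O)oc2c1)CC/C=C(\C)C[C@H](O)[C@@H](O)C(C)(C)O | target

**Count and risks**

Total steps: 13. Longest linear sequence: 10 steps (steps 1–7, then 11–13); the coumarin branch (steps 8–10) is three steps.

Steps most likely to fail:

1. Step 11. The oxocarbenium ion may be intercepted by a methyl group from aluminium, may alkylate the electron-rich coumarin ring in a Friedel–Crafts sense, or the chloroaluminium Lewis acids may open the acetonide before the alkenyl transfer occurs. The fallback sets out from 14 and 17 and returns at 20. Alkenylalane 19, generated from 14 as in step 11, would be trapped with paraformaldehyde instead, the established carboalumination–hydroxymethylation, to give (2E,6E)-8-{(4S,5R)-2,2-dimethyl-5-[2-(triethylsilyloxy)propan-2-yl]-1,3-dioxolan-4-yl}-3,7-dimethylocta-2,6-dien-1-ol F1. The methylthiomethyl ether 17 would be unmasked with HgCl2 and CaCO3 in aqueous MeCN to 7-hydroxy-5-(triisopropylsilyloxy)-2H-chromen-2-one F2. A Mitsunobu etherification of F1 with F2 (PPh3, diisopropyl azodicarboxylate, THF, 0 °C) would then give 20. This detour also makes step 10 and chloromethyl ether 18 unnecessary.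

2. Step 13. The hindered trans-dioxolane may hydrolyse so slowly that the acid needed ionises the allylic aryl ether or drives a side-chain hydroxyl onto the C6′=C7′ alkene. The fallback sets out from 14 and returns at 22, moving the acid step ahead of the coumarin coupling. Camphorsulfonic acid in MeOH would convert 14 into (3R,4S,6E)-2,6-dimethylundec-6-en-10-yne-2,3,4-triol F3. TESOTf and 2,6-lutidine would give (3R,4S,6E)-2,6-dimethyl-2,3,4-tris(triethylsilyloxy)undec-6-en-10-yne F4. Methylalumination as in step 11 would give dimethyl[(1E,5E,8S,9R)-2,6,10-trimethyl-8,9,10-tris(triethylsilyloxy)undeca-1,5-dien-1-yl]aluminium F5 (not isolated), captured by 18 to give 7-{[(2E,6E,9S,10R)-3,7,11-trimethyl-9,10,11-tris(triethylsilyloxy)dodeca-2,6-dien-1-yl]oxy}-5-(triisopropylsilyloxy)-2H-chromen-2-one F6. Bu4NF would then remove all four silyl groups in one operation to give 22, so that no acid meets the finished ether.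

3. Step 8. Alkylation may be poorly regioselective, with attack at O5 and double alkylation competing with the wanted 7-O-alkylation. The fallback sets out from 15 and returns at 17, bypassing 16. Both phenols would be silylated (TIPSCl, imidazole, DMF) to 5,7-bis(triisopropylsilyloxy)-2H-chromen-2-one F7. One equivalent of CsF in DMF at 0 °C should cleave the unhindered and more labile 7-O-silyl ether to cesium 2-oxo-5-(triisopropylsilyloxy)-2H-chromen-7-olate F8 (not isolated). F8 would be alkylated in the same flask with chloromethyl methyl sulfide, a fluoride-mediated desilylation–alkylation of an aryl silyl ether, to give 17.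

Further compounds
F1 | step 11 | (2E,6E)-8-{(4S,5R)-2,2-dimethyl-5-[2-(triethylsilyloxy)propan-2-yl]-1,3-dioxolan-4-yl}-3,7-dimethylocta-2,6-dien-1-ol | C/C(=C\CO)CC/C=C(\C)C[C@@H]1OC(C)(C)O[C@H]1C(C)(C)O[Si](CC)(CC)CC
F2 | step 11 | 7-hydroxy-5-(triisopropylsilyloxy)-2H-chromen-2-one | Oc1cc(O[Si](C(C)C)(C(C)C)C(C)C)c2ccc(=O)oc2c1
F3 | step 13 | (3R,4S,6E)-2,6-dimethylundec-6-en-10-yne-2,3,4-triol | C#CCC/C=C(\C)C[C@H](O)[C@@H](O)C(C)(C)O
F4 | step 13 | (3R,4S,6E)-2,6-dimethyl-2,3,4-tris(triethylsilyloxy)undec-6-en-10-yne | C#CCC/C=C(\C)C[C@H](O[Si](CC)(CC)CC)[C@@H](O[Si](CC)(CC)CC)C(C)(C)O[Si](CC)(CC)CC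
F5 | step 13 | dimethyl[(1E,5E,8S,9R)-2,6,10-trimethyl-8,9,10-tris(triethylsilyloxy)undeca-1,5-dien-1-yl]aluminium | C[Al](C)/C=C(\C)CC/C=C(\C)C[C@H](O[Si](CC)(CC)CC)[C@@H](O[Si](CC)(CC)CC)C(C)(C)O[Si](CC)(CC)CC
F6 | step 13 | 7-{[(2E,6E,9S,10R)-3,7,11-trimethyl-9,10,11-tris(triethylsilyloxy)dodeca-2,6-dien-1-yl]oxy}-5-(triisopropylsilyloxy)-2H-chromen-2-one | C/C(=C\COc1cc(O[Si](C(C)C)(C(C)C)C(C)C)c2ccc(=O)oc2c1)CC/C=C(\C)C[C@H](O[Si](CC)(CC)CC)[C@@H](O[Si](CC)(CC)CC)C(C)(C)O[Si](CC)(CC)CC
F7 | step 8 | 5,7-bis(triisopropylsilyloxy)-2H-chromen-2-one | CC(C)[Si](Oc1cc(O[Si](C(C)C)(C(C)C)C(C)C)c2ccc(=O)oc2c1)(C(C)C)C(C)C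
F8 | step 8 | cesium 2-oxo-5-(triisopropylsilyloxy)-2H-chromen-7-olate | [Cs+].[O-]c1cc(O[Si](C(C)C)(C(C)C)C(C)C)c2ccc(=O)oc2c1
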